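**Retrosynthetic overview**
1. Feature: in the ten-membered carbocycle (ring A, C1–C10; C14 on C10, C15 on C4) C7 lies between the oxygen-bearing C8 and C6, the allylic CH2 of the C4=C5 olefin, so C6–C7 joins the α-carbon of a C8 ketone to an allyl terminus.
2. Target 35 ⇐ C14–OPMB cleavage, C15 acylation, C11 methylenation and C8 reduction/lactonisation (γ-lactone ring B, formed last) from ten-membered ketone 26.
3. 26 ⇐ twelve-membered allyl β-keto lactone 25 by palladium-catalysed CO2 extrusion with C6–C7 bond formation (ring A formed by 12→10 contraction).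
4. 25 ⇐ C7 alkylation of macrolactone 23 ⇐ acylketene macrolactonisation of hydroxy acyl Meldrum's acid 21 ⇐ β,γ-unsaturated acid 18.
5. 18 ⇐ two 2-metalloallyl ether additions (both from 2-bromoallyl alcohol), each followed by a rearrangement: Johnson–Claisen for C4=C5 (C3 trans to C6), Still [2,3]-Wittig for C10=C1 (C9 cis to C2).

Key step: step 14

Assumption: one enantiomer of t-Bu-PHOX is used in step 14; the sense of induction at C7 cannot be predicted for this tethered enolate, and the hand that favours the 7R ketone is assigned by a test reaction.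
Design note: C9 is bonded directly to olefinic C10, so the C8–C9–C10 unit cannot arise by γ-alkylation of a 6-methyl dioxinone; the acylketene is generated from the acyl Meldrum's acid of 18 instead. C15 carries TBDPS, C14 PMB (no silyl group next to the alkoxide of step 7) and C12 is a methyl ester (lactonisation without strong acid). Germacrane numbering is used throughout.

**Step 1**
Reactants: 1 2-bromoprop-2-en-1-ol
Product: 2 [(2-bromoprop-2-en-1-yl)oxy](tert-butyl)diphenylsilane
Conditions: TBDPSCl, imidazole, CH2Cl2, 0 °C to rt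
Reagents that add atoms: tert-butyl(chloro)diphenylsilane, CC(C)(C)[Si](Cl)(c1ccccc1)c1ccccc1
Why: Standard silylation of a primary alcohol; this robust silyl ether becomes the C15–O protecting group that is removed only in step 17.

**Step 2**
Reactants: 2 [(2-bromoprop-2-en-1-yl)oxy](tert-butyl)diphenylsilane; 3 2-[(tert-butyldimethylsilyl)oxy]acetaldehyde
Product: 5 rac-1-[(tert-butyldimethylsilyl)oxy]-3-{[(tert-butyldiphenylsilyl)oxy]methyl}but-3-en-2-ol, via vinylchromium dichloride 4 (not isolated)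
Conditions: CrCl2 (4 equiv), NiCl2 (2 mol %), DMF, rt; aq. work-up
Reagents that add atoms: none
Why: Nozaki–Hiyama–Kishi coupling of a 2-bromoalkene with an aldehyde forms C4–C5 under non-basic conditions, avoiding a 2-lithioallyl silyl ether that could suffer silyl migration or allene formation; the C5 carbinol centre is racemic and is destroyed in step 3.

**Step 3**
Reactants: 5 rac-1-[(tert-butyldimethylsilyl)oxy]-3-{[(tert-butyldiphenylsilyl)oxy]methyl}but-3-en-2-ol; 6 triethyl orthoacetate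
Product: 8 ethyl (4Z)-6-[(tert-butyldimethylsilyl)oxy]-4-{[(tert-butyldiphenylsilyl)oxy]methyl}hex-4-enoate (C3 trans to C6), via mixed ketene acetal 7 (not isolated)
Conditions: MeC(OEt)3 (6 equiv), EtCO2H (0.1 equiv), 140 °C, EtOH distilled off
Reagents that add atoms: none
Why: Johnson–Claisen rearrangement through a chair transition state with the CH2OTBS group equatorial forms C2–C3 and should place C3 trans to C6 across the new C4=C5 bond (Z by CIP because of C15–O).

**Step 4**
Reactants: 8 ethyl (4Z)-6-[(tert-butyldimethylsilyl)oxy]-4-{[(tert-butyldiphenylsilyl)oxy]methyl}hex-4-enoate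
Product: 9 (4Z)-6-[(tert-butyldimethylsilyl)oxy]-4-{[(tert-butyldiphenylsilyl)oxy]methyl}hex-4-enal
Conditions: i-Bu2AlH (1.1 equiv), CH2Cl2, −78 °C; aq. KNaC4H4O6 (potassium sodium tartrate)
Reagents that add atoms: none
Why: Partial reduction of an unhindered ethyl ester at low temperature stops at the aluminium hemiacetal, which releases the C1 aldehyde on work-up; silyl ethers and the olefin are inert.

**Step 5**
Reactants: 1 2-bromoprop-2-en-1-ol
Product: 10 1-{[(2-bromoprop-2-en-1-yl)oxy]methyl}-4-methoxybenzene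
Conditions: NaH, 4-methoxybenzyl chloride, Bu4NI (cat.), THF, 0 °C to rt
Reagents that add atoms: 4-methoxybenzyl chloride, COc1ccc(CCl)cc1
Why: Williamson etherification of a primary alkoxide with a benzylic chloride gives the PMB ether that will protect C14–O to the last step.

**Step 6**
Reactants: 10 1-{[(2-bromoprop-2-en-1-yl)oxy]methyl}-4-methoxybenzene; 9 (4Z)-6-[(tert-butyldimethylsilyl)oxy]-4-{[(tert-butyldiphenylsilyl)oxy]methyl}hex-4-enal
Product: 12 rac-(6Z)-8-[(tert-butyldimethylsilyl)oxy]-6-{[(tert-butyldiphenylsilyl)oxy]methyl}-2-{[(4-methoxyphenyl)methoxy]methyl}octa-1,6-dien-3-ol, via vinyllithium 11 (not isolated)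
Conditions: t-BuLi (2.1 equiv), Et2O, −78 °C; then 9, −78 °C; aq. NH4Cl
Reagents that add atoms: none
Why: Bromine–lithium exchange and 1,2-addition of the 2-lithioallyl ether (kept at −78 °C to prevent β-alkoxide loss) forms C1–C10; the C1 carbinol centre is racemic and is consumed in step 8.

**Step 7**
Reactants: 12 rac-(6Z)-8-[(tert-butyldimethylsilyl)oxy]-6-{[(tert-butyldiphenylsilyl)oxy]methyl}-2-{[(4-methoxyphenyl)methoxy]methyl}octa-1,6-dien-3-ol; 13 tributyl(iodomethyl)stannane
Product: 14 tributyl{[((6Z)-8-[(tert-butyldimethylsilyl)oxy]-6-{[(tert-butyldiphenylsilyl)oxy]methyl}-2-{[(4-methoxyphenyl)methoxy]methyl}octa-1,6-dien-3-yl)oxy]methyl}stannane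
Conditions: KH, 18-crown-6 (cat.), THF, 0 °C; then 13, rt
Reagents that add atoms: none
Why: Williamson O-alkylation of the secondary allylic alkoxide with the iodomethylstannane installs the future C8; the neighbouring oxygen carries PMB, so no silyl group can migrate to the alkoxide.

**Step 8**
Reactants: 14 tributyl{[((6Z)-8-[(tert-butyldimethylsilyl)oxy]-6-{[(tert-butyldiphenylsilyl)oxy]methyl}-2-{[(4-methoxyphenyl)methoxy]methyl}octa-1,6-dien-3-yl)oxy]methyl}stannane
Product: 16 (3E,7Z)-9-[(tert-butyldimethylsilyl)oxy]-7-{[(tert-butyldiphenylsilyl)oxy]methyl}-3-{[(4-methoxyphenyl)methoxy]methyl}nona-3,7-dien-1-ol (C9 cis to C2; C3 trans to C6), via alkoxymethyllithium 15 (not isolated)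
Conditions: n-BuLi (1.5 equiv), THF, −78 °C; aq. NH4Cl
Reagents that add atoms: none
Why: Tin–lithium exchange triggers the Still variant of the [2,3]-Wittig rearrangement, forming C8–C9; the C2 chain should sit pseudo-axial in the envelope transition state to avoid allylic strain with the C14 substituent on C10, which places C9 cis to C2 across the new C10=C1 bond (E by CIP because of C14–O).

**Step 9**
Reactants: 16 (3E,7Z)-9-[(tert-butyldimethylsilyl)oxy]-7-{[(tert-butyldiphenylsilyl)oxy]methyl}-3-{[(4-methoxyphenyl)methoxy]methyl}nona-3,7-dien-1-ol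
Product: 18 (3E,7Z)-9-[(tert-butyldimethylsilyl)oxy]-7-{[(tert-butyldiphenylsilyl)oxy]methyl}-3-{[(4-methoxyphenyl)methoxy]methyl}nona-3,7-dienoic acid, via aldehyde 17 (not isolated)
Conditions: Dess–Martin periodinane, NaHCO3, CH2Cl2, 0 °C; then NaClO2, NaH2PO4, 2-methylbut-2-ene, t-BuOH/H2O, 0 °C
Reagents that add atoms: sodium chlorite, [Na+].[O-]Cl=O
Why: Buffered Dess–Martin oxidation followed at once by Pinnick oxidation takes the homoallylic alcohol to the β,γ-unsaturated C8 acid under near-neutral conditions that should not move the C10=C1 bond into conjugation, with the alkene scavenger protecting the olefins and the PMB ether from hypochlorite.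

**Step 10**
Reactants: 18 (3E,7Z)-9-[(tert-butyldimethylsilyl)oxy]-7-{[(tert-butyldiphenylsilyl)oxy]methyl}-3-{[(4-methoxyphenyl)methoxy]methyl}nona-3,7-dienoic acid; 19 2,2-dimethyl-1,3-dioxane-4,6-dione (Meldrum's acid)
Product: 20 5-[(3E,7Z)-9-[(tert-butyldimethylsilyl)oxy]-7-{[(tert-butyldiphenylsilyl)oxy]methyl}-1-hydroxy-3-{[(4-methoxyphenyl)methoxy]methyl}nona-3,7-dien-1-ylidene]-2,2-dimethyl-1,3-dioxane-4,6-dione
Conditions: DCC, DMAP (1.5 equiv), CH2Cl2, 0 °C to rt; cold aq. KHSO4 wash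
Reagents that add atoms: none
Why: Carbodiimide-mediated C-acylation of Meldrum's acid gives the enolised acyl Meldrum's acid, a latent acylketene that supplies C7 and the lactone carbonyl.

**Step 11**
Reactants: 20 acyl Meldrum's acid with C6–OTBS
Product: 21 5-[(3E,7Z)-7-{[(tert-butyldiphenylsilyl)oxy]methyl}-1,9-dihydroxy-3-{[(4-methoxyphenyl)methoxy]methyl}nona-3,7-dien-1-ylidene]-2,2-dimethyl-1,3-dioxane-4,6-dione
Conditions: HF·pyridine, pyridine, THF, 0 °C
Reagents that add atoms: none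
Why: Buffered HF cleaves the primary TBS ether much faster than the TBDPS ether and does not touch the PMB ether or the acid-stable acyl Meldrum's acid, freeing the C6 hydroxyl.

**Step 12**
Reactants: 21 hydroxy acyl Meldrum's acid
Product: 23 (6E,10Z)-10-{[(tert-butyldiphenylsilyl)oxy]methyl}-6-{[(4-methoxyphenyl)methoxy]methyl}-1-oxacyclododeca-6,10-diene-2,4-dione, via acylketene 22 (not isolated)
Conditions: toluene, 110 °C, slow addition to a final 0.001 M
Reagents that add atoms: none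
Why: Thermal loss of acetone and CO2 gives an acylketene that is trapped by the C6 hydroxyl (acylketene macrolactonisation), closing the twelve-membered allyl β-keto lactone; the two trisubstituted olefins restrict the chain and dilution suppresses diolide formation.

**Step 13**
Reactants: 23 twelve-membered β-keto lactone; 24 methyl bromoacetate
Product: 25 methyl 2-[(6E,10Z)-10-{[(tert-butyldiphenylsilyl)oxy]methyl}-6-{[(4-methoxyphenyl)methoxy]methyl}-2,4-dioxo-1-oxacyclododeca-6,10-dien-3-yl]acetate (racemic at C7)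
Conditions: K2CO3 (1.5 equiv), 24 (1.05 equiv), acetone, rt
Reagents that add atoms: none
Why: The doubly activated C7–H is the only proton removed by carbonate, and C-alkylation of the β-keto ester enolate with the α-bromo ester installs C11–C12; the C7 configuration is irrelevant because this centre becomes an enolate in step 14.

**Step 14**
Reactants: 25 methyl 2-[(6E,10Z)-10-{[(tert-butyldiphenylsilyl)oxy]methyl}-6-{[(4-methoxyphenyl)methoxy]methyl}-2,4-dioxo-1-oxacyclododeca-6,10-dien-3-yl]acetate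
Product: 26 methyl 2-[(1R,3Z,7E)-4-{[(tert-butyldiphenylsilyl)oxy]methyl}-8-{[(4-methoxyphenyl)methoxy]methyl}-10-oxocyclodeca-3,7-dien-1-yl]acetate (7R)
Conditions: Pd2(dba)3 (5 mol %, zerovalent palladium), t-Bu-PHOX (12.5 mol %, enantiomer as required for 7R), toluene, 0.005 M, 30 °C
Reagents that add atoms: none
Why: Proposed new method: zerovalent palladium ionises the allylic C6–O bond of 25 to a π-allylpalladium (C4–C5–C6) β-keto carboxylate, CO2 is lost to give the C7 enolate of the C8 ketone on the same chain, and C7 adds to the unsubstituted terminus C6; the closest known reaction type is the Tsuji–Trost decarboxylative allylation of allyl β-keto esters with phosphinooxazoline ligands, which has not been run as a contraction of a macrolactone to a medium carbocycle. Ring A closes by intramolecular C-allylation (C6–C7) inside this ion pair, so the O–C(=O) unit of the twelve-membered ring is excised and a ten-membered carbocycle containing the whole allyl unit results, irreversibly because CO2 leaves. The new C7 stereocentre is set by the chiral P,N-ligand on the palladium-bound enolate, which has to deliver C6 to the face that gives 7R. The step needs attack at C6 and not at C4, C- and not O-allylation, retention of the C4=C5 geometry, and loss of CO2 before C–C bond formation although C7 carries an acidic hydrogen. The fully substituted C4 terminus disfavours branched attack and syn–anti exchange of the allyl unit, C10=C1 is not involved, and base-free toluene at high dilution is chosen to keep the enolate on palladium and to suppress proton transfer, oligomerisation and epimerisation of the product.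

**Step 15**
Reactants: 26 methyl 2-[(1R,3Z,7E)-4-{[(tert-butyldiphenylsilyl)oxy]methyl}-8-{[(4-methoxyphenyl)methoxy]methyl}-10-oxocyclodeca-3,7-dien-1-yl]acetate
Product: 28 (3aR,5Z,9E,11aS)-6-{[(tert-butyldiphenylsilyl)oxy]methyl}-10-{[(4-methoxyphenyl)methoxy]methyl}-3a,4,7,8,11,11a-hexahydrocyclodeca[b]furan-2(3H)-one (trans-fused; 7R,8S), via hydroxy ester 27 (not isolated)
Conditions: (R)-2-methyl-CBS-oxazaborolidine (1.0 equiv), catecholborane (2 equiv), toluene, −78 °C; MeOH then pH 7 buffer; then PPTS (0.2 equiv), toluene, 60 °C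
Reagents that add atoms: none
Why: In this Corey–Bakshi–Shibata reduction the (R)-oxazaborolidine should bind the C8 ketone with branched C7 as the large and the C9 methylene as the small group and deliver hydride to the face giving 8S (reagent control, which would also divert any 7S ketone to a separable cis diastereomer), after which mild acid-catalysed acyl substitution of the methyl ester by the C8 hydroxyl closes the trans-fused γ-lactone (ring B) without touching C7 or C8.

**Step 16**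
Reactants: 28 trans-fused lactone
Product: 31 (3aR,5Z,9E,11aS)-6-{[(tert-butyldiphenylsilyl)oxy]methyl}-10-{[(4-methoxyphenyl)methoxy]methyl}-3-methylidene-3a,4,7,8,11,11a-hexahydrocyclodeca[b]furan-2(3H)-one, via Mannich base 29 (not isolated), via ammonium iodide 30 (not isolated)
Conditions: LiN(i-Pr)2 (1.2 equiv), THF, −78 °C; CH2=NMe2+ I−, −78 °C to rt; then MeI, MeOH, rt; then aq. NaHCO3, CH2Cl2
Reagents that add atoms: N,N-dimethylmethyleneiminium iodide (Eschenmoser's salt), C=[N+](C)C.[I-]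
Why: Kinetic deprotonation at C11 (the only α-position of the lactone), Mannich aminomethylation, N-methylation and E1cB loss of trimethylamine is the standard α-methylenation of γ-butyrolactones; the transient C11 centre disappears and C7 and C8 are not enolisable.

**Step 17**
Reactants: 31 α-methylene lactone with C15–OTBDPS
Product: 32 (3aR,5Z,9E,11aS)-6-(hydroxymethyl)-10-{[(4-methoxyphenyl)methoxy]methyl}-3-methylidene-3a,4,7,8,11,11a-hexahydrocyclodeca[b]furan-2(3H)-one
Conditions: HF·pyridine, THF, 0 °C to rt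
Reagents that add atoms: none
Why: Acidic fluoride removes the primary TBDPS ether without base, so the Michael-acceptor lactone and the PMB ether at C14 are left intact and only the C15 hydroxyl is freed.

**Step 18**
Reactants: 32 C15 alcohol; 33 2-hydroxy-2-methylpropanoic acid
Product: 34 [(3aR,5Z,9E,11aS)-10-{[(4-methoxyphenyl)methoxy]methyl}-3-methylidene-2-oxo-2,3,3a,4,7,8,11,11a-octahydrocyclodeca[b]furan-6-yl]methyl 2-hydroxy-2-methylpropanoate
Conditions: 33 (3 equiv), DCC (3 equiv), DMAP (0.2 equiv), CH2Cl2, 0 °C to rt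
Reagents that add atoms: none
Why: Steglich esterification acylates the primary allylic C15 hydroxyl far faster than the tertiary hydroxyl of the acid, so the hydroxy acid can be used unprotected.

**Step 19**
Reactants: 34 C14 PMB ether
Product: 35 [(3aR,5Z,9E,11aS)-10-(hydroxymethyl)-3-methylidene-2-oxo-2,3,3a,4,7,8,11,11a-octahydrocyclodeca[b]furan-6-yl]methyl 2-hydroxy-2-methylpropanoate (CNP0194188.1)
Conditions: DDQ (1.3 equiv), CH2Cl2/pH 7 phosphate buffer (10:1), 0 °C
Reagents that add atoms: none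
Why: Oxidative cleavage of the electron-rich PMB ether by DDQ under buffered conditions is faster than oxidation of the allylic alcohol it liberates and leaves both esters, the enoate and the olefins untouched.

**Compound list**
1 | 2-bromoprop-2-en-1-ol | C=C(Br)CO | starting material
2 | [(2-bromoprop-2-en-1-yl)oxy](tert-butyl)diphenylsilane | C=C(Br)CO[Si](c1ccccc1)(c1ccccc1)C(C)(C)C | intermediate
3 | 2-[(tert-butyldimethylsilyl)oxy]acetaldehyde | O=CCO[Si](C)(C)C(C)(C)C | starting material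
4 | (3-{[tert-butyl(diphenyl)silyl]oxy}prop-1-en-2-yl)chromium dichloride | C=C(CO[Si](c1ccccc1)(c1ccccc1)C(C)(C)C)[Cr](Cl)Cl | intermediate
5 | rac-1-[(tert-butyldimethylsilyl)oxy]-3-{[(tert-butyldiphenylsilyl)oxy]methyl}but-3-en-2-ol | C=C(CO[Si](c1ccccc1)(c1ccccc1)C(C)(C)C)C(O)CO[Si](C)(C)C(C)(C)C | intermediate
6 | triethyl orthoacetate | CCOC(C)(OCC)OCC | starting material
7 | 1-ethoxyvinyl ether of 5 (mixed ketene acetal) | C=C(OCC)OC(CO[Si](C)(C)C(C)(C)C)C(=C)CO[Si](c1ccccc1)(c1ccccc1)C(C)(C)C | intermediate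
8 | ethyl (4Z)-6-[(tert-butyldimethylsilyl)oxy]-4-{[(tert-butyldiphenylsilyl)oxy]methyl}hex-4-enoate | CCOC(=O)CC/C(CO[Si](c1ccccc1)(c1ccccc1)C(C)(C)C)=C/CO[Si](C)(C)C(C)(C)C | intermediate
9 | (4Z)-6-[(tert-butyldimethylsilyl)oxy]-4-{[(tert-butyldiphenylsilyl)oxy]methyl}hex-4-enal | O=CCC/C(CO[Si](c1ccccc1)(c1ccccc1)C(C)(C)C)=C/CO[Si](C)(C)C(C)(C)C | intermediate
10 | 1-{[(2-bromoprop-2-en-1-yl)oxy]methyl}-4-methoxybenzene | C=C(Br)COCc1ccc(OC)cc1 | intermediate
11 | {3-[(4-methoxyphenyl)methoxy]prop-1-en-2-yl}lithium | [Li]C(=C)COCc1ccc(OC)cc1 | intermediate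
12 | rac-(6Z)-8-[(tert-butyldimethylsilyl)oxy]-6-{[(tert-butyldiphenylsilyl)oxy]methyl}-2-{[(4-methoxyphenyl)methoxy]methyl}octa-1,6-dien-3-ol | C=C(COCc1ccc(OC)cc1)C(O)CC/C(CO[Si](c1ccccc1)(c1ccccc1)C(C)(C)C)=C/CO[Si](C)(C)C(C)(C)C | intermediate
13 | tributyl(iodomethyl)stannane | CCCC[Sn](CCCC)(CCCC)CI | starting material
14 | (tributylstannyl)methyl ether of 12 | C=C(COCc1ccc(OC)cc1)C(OC[Sn](CCCC)(CCCC)CCCC)CC/C(CO[Si](c1ccccc1)(c1ccccc1)C(C)(C)C)=C/CO[Si](C)(C)C(C)(C)C | intermediate
15 | lithiomethyl ether of 12 | C=C(COCc1ccc(OC)cc1)C(OC[Li])CC/C(CO[Si](c1ccccc1)(c1ccccc1)C(C)(C)C)=C/CO[Si](C)(C)C(C)(C)C | intermediate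
16 | (3E,7Z)-9-[(tert-butyldimethylsilyl)oxy]-7-{[(tert-butyldiphenylsilyl)oxy]methyl}-3-{[(4-methoxyphenyl)methoxy]methyl}nona-3,7-dien-1-ol | OCC/C(COCc1ccc(OC)cc1)=C\CC/C(CO[Si](c1ccccc1)(c1ccccc1)C(C)(C)C)=C/CO[Si](C)(C)C(C)(C)C | intermediate
17 | (3E,7Z)-9-[(tert-butyldimethylsilyl)oxy]-7-{[(tert-butyldiphenylsilyl)oxy]methyl}-3-{[(4-methoxyphenyl)methoxy]methyl}nona-3,7-dienal | O=CC/C(COCc1ccc(OC)cc1)=C\CC/C(CO[Si](c1ccccc1)(c1ccccc1)C(C)(C)C)=C/CO[Si](C)(C)C(C)(C)C | intermediate
18 | (3E,7Z)-9-[(tert-butyldimethylsilyl)oxy]-7-{[(tert-butyldiphenylsilyl)oxy]methyl}-3-{[(4-methoxyphenyl)methoxy]methyl}nona-3,7-dienoic acid | OC(=O)C/C(COCc1ccc(OC)cc1)=C\CC/C(CO[Si](c1ccccc1)(c1ccccc1)C(C)(C)C)=C/CO[Si](C)(C)C(C)(C)C | intermediate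
19 | 2,2-dimethyl-1,3-dioxane-4,6-dione (Meldrum's acid) | CC1(C)OC(=O)CC(=O)O1 | starting material
20 | 5-[(3E,7Z)-9-[(tert-butyldimethylsilyl)oxy]-7-{[(tert-butyldiphenylsilyl)oxy]methyl}-1-hydroxy-3-{[(4-methoxyphenyl)methoxy]methyl}nona-3,7-dien-1-ylidene]-2,2-dimethyl-1,3-dioxane-4,6-dione | OC(C/C(COCc1ccc(OC)cc1)=C\CC/C(CO[Si](c1ccccc1)(c1ccccc1)C(C)(C)C)=C/CO[Si](C)(C)C(C)(C)C)=C2C(=O)OC(C)(C)OC2=O | intermediate
21 | 5-[(3E,7Z)-7-{[(tert-butyldiphenylsilyl)oxy]methyl}-1,9-dihydroxy-3-{[(4-methoxyphenyl)methoxy]methyl}nona-3,7-dien-1-ylidene]-2,2-dimethyl-1,3-dioxane-4,6-dione | OC(C/C(COCc1ccc(OC)cc1)=C\CC/C(CO[Si](c1ccccc1)(c1ccccc1)C(C)(C)C)=C/CO)=C2C(=O)OC(C)(C)OC2=O | intermediate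
22 | (5E,9Z)-9-{[(tert-butyldiphenylsilyl)oxy]methyl}-11-hydroxy-5-{[(4-methoxyphenyl)methoxy]methyl}undeca-1,5,9-triene-1,3-dione (acylketene) | O=C=CC(=O)C/C(COCc1ccc(OC)cc1)=C\CC/C(CO[Si](c1ccccc1)(c1ccccc1)C(C)(C)C)=C/CO | intermediate
23 | (6E,10Z)-10-{[(tert-butyldiphenylsilyl)oxy]methyl}-6-{[(4-methoxyphenyl)methoxy]methyl}-1-oxacyclododeca-6,10-diene-2,4-dione | O=C1C/C(COCc2ccc(OC)cc2)=C\CC/C(CO[Si](c2ccccc2)(c2ccccc2)C(C)(C)C)=C/COC(=O)C1 | intermediate
24 | methyl bromoacetate | COC(=O)CBr | starting material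
25 | methyl 2-[(6E,10Z)-10-{[(tert-butyldiphenylsilyl)oxy]methyl}-6-{[(4-methoxyphenyl)methoxy]methyl}-2,4-dioxo-1-oxacyclododeca-6,10-dien-3-yl]acetate (racemic at C7) | O=C1C/C(COCc2ccc(OC)cc2)=C\CC/C(CO[Si](c2ccccc2)(c2ccccc2)C(C)(C)C)=C/COC(=O)C1CC(=O)OC | intermediate
26 | methyl 2-[(1R,3Z,7E)-4-{[(tert-butyldiphenylsilyl)oxy]methyl}-8-{[(4-methoxyphenyl)methoxy]methyl}-10-oxocyclodeca-3,7-dien-1-yl]acetate | O=C1C/C(COCc2ccc(OC)cc2)=C\CC/C(CO[Si](c2ccccc2)(c2ccccc2)C(C)(C)C)=C/C[C@@H]1CC(=O)OC | intermediate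
27 | methyl 2-[(1R,3Z,7E,10S)-4-{[(tert-butyldiphenylsilyl)oxy]methyl}-10-hydroxy-8-{[(4-methoxyphenyl)methoxy]methyl}cyclodeca-3,7-dien-1-yl]acetate | O[C@H]1C/C(COCc2ccc(OC)cc2)=C\CC/C(CO[Si](c2ccccc2)(c2ccccc2)C(C)(C)C)=C/C[C@@H]1CC(=O)OC | intermediate
28 | (3aR,5Z,9E,11aS)-6-{[(tert-butyldiphenylsilyl)oxy]methyl}-10-{[(4-methoxyphenyl)methoxy]methyl}-3a,4,7,8,11,11a-hexahydrocyclodeca[b]furan-2(3H)-one | C1C(=O)O[C@H]2C/C(COCc3ccc(OC)cc3)=C\CC/C(CO[Si](c3ccccc3)(c3ccccc3)C(C)(C)C)=C/C[C@H]12 | intermediate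
29 | 3-[(dimethylamino)methyl] derivative of 28 (C11 epimers) | CN(C)CC1C(=O)O[C@H]2C/C(COCc3ccc(OC)cc3)=C\CC/C(CO[Si](c3ccccc3)(c3ccccc3)C(C)(C)C)=C/C[C@H]12 | intermediate
30 | 3-[(trimethylammonio)methyl] derivative of 28, iodide | C[N+](C)(C)CC1C(=O)O[C@H]2C/C(COCc3ccc(OC)cc3)=C\CC/C(CO[Si](c3ccccc3)(c3ccccc3)C(C)(C)C)=C/C[C@H]12.[I-] | intermediate
31 | (3aR,5Z,9E,11aS)-6-{[(tert-butyldiphenylsilyl)oxy]methyl}-10-{[(4-methoxyphenyl)methoxy]methyl}-3-methylidene-3a,4,7,8,11,11a-hexahydrocyclodeca[b]furan-2(3H)-one | C=C1C(=O)O[C@H]2C/C(COCc3ccc(OC)cc3)=C\CC/C(CO[Si](c3ccccc3)(c3ccccc3)C(C)(C)C)=C/C[C@H]12 | intermediate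
32 | (3aR,5Z,9E,11aS)-6-(hydroxymethyl)-10-{[(4-methoxyphenyl)methoxy]methyl}-3-methylidene-3a,4,7,8,11,11a-hexahydrocyclodeca[b]furan-2(3H)-one | C=C1C(=O)O[C@H]2C/C(COCc3ccc(OC)cc3)=C\CC/C(CO)=C/C[C@H]12 | intermediate
33 | 2-hydroxy-2-methylpropanoic acid | CC(C)(O)C(=O)O | starting material
34 | [(3aR,5Z,9E,11aS)-10-{[(4-methoxyphenyl)methoxy]methyl}-3-methylidene-2-oxo-2,3,3a,4,7,8,11,11a-octahydrocyclodeca[b]furan-6-yl]methyl 2-hydroxy-2-methylpropanoate | C=C1C(=O)O[C@H]2C/C(COCc3ccc(OC)cc3)=C\CC/C(COC(=O)C(C)(C)O)=C/C[C@H]12 | intermediate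
35 | [(3aR,5Z,9E,11aS)-10-(hydroxymethyl)-3-methylidene-2-oxo-2,3,3a,4,7,8,11,11a-octahydrocyclodeca[b]furan-6-yl]methyl 2-hydroxy-2-methylpropanoate | C=C1C(=O)O[C@H]2C/C(CO)=C\CC/C(COC(=O)C(C)(C)O)=C/C[C@H]12 | target

**Totals**
Total step count: 19. Longest linear sequence: 18 steps (steps 1–4 and 6–19; step 5 is a one-step side branch).

**Steps most likely to fail**

Step 14 (ring contraction). The closure may not compete with β-hydride loss from the hindered π-allyl unit, with oligomerisation or with O-allylation. In addition, because C7 carries an acidic hydrogen, C–C bond formation may precede loss of CO2, or the product may epimerise, so that the ligand no longer controls C7. The fallback uses known reactions, sets out from 20 and returns at 26. Heating 20 with prop-2-en-1-ol in toluene (90 °C) should give the open-chain allyl β-keto ester F1. HF·pyridine then frees the C6 hydroxyl in the hydroxy β-keto ester F2, and CBr4/PPh3 converts it into the C6 allylic bromide F3. Cs2CO3 in MeCN at high dilution should close ring A by intramolecular C7-alkylation to the ten-membered allyl β-keto ester F4. K2CO3 and 24 in acetone then add the C11–C12 unit to give the C7-quaternary keto diester F5. Finally Pd(OAc)2, t-Bu-PHOX of the appropriate hand and HCO2H in dioxane at 40 °C (enantioselective decarboxylative protonation of an α-quaternary allyl β-keto ester) remove the allyl ester and set C7–H under ligand control, giving 26.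

Step 15 (C8 reduction). The conformational bias of the ten-membered ring may override the oxazaborolidine, giving poor facial selectivity or the 8R alcohol. The fallback sets out from 26 and returns at 28. It uses substrate control instead: NaBH4/CeCl3·7H2O in MeOH at −40 °C should attack from the ring periphery. If this gives the 8S alcohol, it lactonises directly to 28 under the PPTS conditions. If it gives the cis-configured 8R hydroxy ester F6, the crude alcohol is inverted at C8 by Mitsunobu esterification (PPh3, DIAD, 4-nitrobenzoic acid) to the 8S 4-nitrobenzoate F7; K2CO3 in MeOH then cleaves the benzoate and the released 8S alkoxide closes the trans-lactone 28.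

Step 12 (macrolactonisation). At the temperature needed to generate the acylketene, intermolecular trapping (diolide, oligomers) or migration of the C10=C1 bond toward the C8 carbonyl may outrun the twelve-membered ring closure. The fallback sets out from 20 and returns at 23, and closes the same ester bond at room temperature by thiophilic activation instead of thermolysis. Heating 20 with 2-methylpropane-2-thiol in toluene (90 °C) should give the S-tert-butyl β-keto thioester F8, and HF·pyridine frees the C6 hydroxyl in the hydroxy thioester F9. Slow addition of F9 to AgO2CCF3 and Na2HPO4 in THF at rt under high dilution should then give 23.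

**Further compounds**
F1 | step 14 | prop-2-en-1-yl (5E,9Z)-11-[(tert-butyldimethylsilyl)oxy]-9-{[(tert-butyldiphenylsilyl)oxy]methyl}-5-{[(4-methoxyphenyl)methoxy]methyl}-3-oxoundeca-5,9-dienoate | C=CCOC(=O)CC(=O)C/C(COCc1ccc(OC)cc1)=C\CC/C(CO[Si](c1ccccc1)(c1ccccc1)C(C)(C)C)=C/CO[Si](C)(C)C(C)(C)C
F2 | step 14 | prop-2-en-1-yl (5E,9Z)-9-{[(tert-butyldiphenylsilyl)oxy]methyl}-11-hydroxy-5-{[(4-methoxyphenyl)methoxy]methyl}-3-oxoundeca-5,9-dienoate | C=CCOC(=O)CC(=O)C/C(COCc1ccc(OC)cc1)=C\CC/C(CO[Si](c1ccccc1)(c1ccccc1)C(C)(C)C)=C/CO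
F3 | step 14 | prop-2-en-1-yl (5E,9Z)-11-bromo-9-{[(tert-butyldiphenylsilyl)oxy]methyl}-5-{[(4-methoxyphenyl)methoxy]methyl}-3-oxoundeca-5,9-dienoate | C=CCOC(=O)CC(=O)C/C(COCc1ccc(OC)cc1)=C\CC/C(CO[Si](c1ccccc1)(c1ccccc1)C(C)(C)C)=C/CBr
F4 | step 14 | prop-2-en-1-yl (3Z,7E)-4-{[(tert-butyldiphenylsilyl)oxy]methyl}-8-{[(4-methoxyphenyl)methoxy]methyl}-10-oxocyclodeca-3,7-diene-1-carboxylate (racemic) | O=C1C/C(COCc2ccc(OC)cc2)=C\CC/C(CO[Si](c2ccccc2)(c2ccccc2)C(C)(C)C)=C/CC1C(=O)OCC=C
F5 | step 14 | prop-2-en-1-yl (3Z,7E)-4-{[(tert-butyldiphenylsilyl)oxy]methyl}-1-(2-methoxy-2-oxoethyl)-8-{[(4-methoxyphenyl)methoxy]methyl}-10-oxocyclodeca-3,7-diene-1-carboxylate (racemic) | O=C1C/C(COCc2ccc(OC)cc2)=C\CC/C(CO[Si](c2ccccc2)(c2ccccc2)C(C)(C)C)=C/CC1(CC(=O)OC)C(=O)OCC=C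
F6 | step 15 | methyl 2-[(1R,3Z,7E,10R)-4-{[(tert-butyldiphenylsilyl)oxy]methyl}-10-hydroxy-8-{[(4-methoxyphenyl)methoxy]methyl}cyclodeca-3,7-dien-1-yl]acetate | O[C@@H]1C/C(COCc2ccc(OC)cc2)=C\CC/C(CO[Si](c2ccccc2)(c2ccccc2)C(C)(C)C)=C/C[C@@H]1CC(=O)OC
F7 | step 15 | methyl 2-[(1R,3Z,7E,10S)-4-{[(tert-butyldiphenylsilyl)oxy]methyl}-8-{[(4-methoxyphenyl)methoxy]methyl}-10-[(4-nitrobenzoyl)oxy]cyclodeca-3,7-dien-1-yl]acetate | O=C(O[C@H]1C/C(COCc2ccc(OC)cc2)=C\CC/C(CO[Si](c2ccccc2)(c2ccccc2)C(C)(C)C)=C/C[C@@H]1CC(=O)OC)c1ccc([N+](=O)[O-])cc1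
F8 | step 12 | S-tert-butyl (5E,9Z)-11-[(tert-butyldimethylsilyl)oxy]-9-{[(tert-butyldiphenylsilyl)oxy]methyl}-5-{[(4-methoxyphenyl)methoxy]methyl}-3-oxoundeca-5,9-dienethioate | CC(C)(C)SC(=O)CC(=O)C/C(COCc1ccc(OC)cc1)=C\CC/C(CO[Si](c1ccccc1)(c1ccccc1)C(C)(C)C)=C/CO[Si](C)(C)C(C)(C)C
F9 | step 12 | S-tert-butyl (5E,9Z)-9-{[(tert-butyldiphenylsilyl)oxy]methyl}-11-hydroxy-5-{[(4-methoxyphenyl)methoxy]methyl}-3-oxoundeca-5,9-dienethioate | CC(C)(C)SC(=O)CC(=O)C/C(COCc1ccc(OC)cc1)=C\CC/C(CO[Si](c1ccccc1)(c1ccccc1)C(C)(C)C)=C/CO
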